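A direct plan would open a six-ring lactone with ammonia and acetylate to 5-acetoxypentanamide A1, then condense A1 with
3-(3,4-dimethoxyphenyl)propanal A2 and a sulfinic acid to the α-amido sulfone A3; base would release the N-acylimine A4,
a thiazolium carbene would add acetaldehyde A5 to it, and the amido ketone A6 would be closed with an ammonium salt in hot acid.
Weakest would be the carbene-catalysed coupling: it has no precedent for an enolisable alkyl acylimine, A4 can slip to the
enamide, A5 condenses with itself under the excess amine, and all this would be risked on the most advanced intermediate.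
Next would be the making of A3: a plain amide adds poorly, and A2 and the acyliminium ion lie three atoms from the
electron-rich arene (aldol, enamide, Friedel–Crafts). Last, the ring would close only at the end, with oxazole formation
competing, after two steps (lactone opening with acetylation, oxidation to A2) that merely adjust functional groups.

**Plan of the new route**
Cuts: the acetate O–acyl bond, then the C4(imidazole)–CH2 bond of the arylethyl arm, then C5–I, last the four ring C–N bonds.
Ring order: the imidazole arises first, from dihydropyran, methylglyoxal and ammonia; the benzene ring is joined afterwards.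
Feature: N1–H/N3 prototropy makes C4 and C5 one position, so the 2,4-dialkylimidazole has a single ring C–H to iodinate,
and the C4–CH2–CH2–aryl arm is the anti-Markovnikov adduct of 3,4-dimethoxystyrene (hydroboration, then sp2–sp3 coupling).
No acylimine, acyl anion or acyliminium ion occurs, no electrophilic carbon lies near the arene, the C4–C5 bond is bought
in methylglyoxal, and ring closure is the first step on bulk chemicals instead of the last on precious material.

Key step: step 3

Remark: N1–H/N3 prototropy is fast, so each 4(5)-substituted imidazole below is one compound; names and SMILES show one tautomer.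

Step 1
Reactants: 1 3,4-dihydro-2H-pyran; 2 methylglyoxal (2-oxopropanal, 40% in water)
Product: 4 4-(4-methyl-1H-imidazol-2-yl)butan-1-ol, via tetrahydro-2H-pyran-2-ol 3 (not isolated)
Conditions: 1, 0.2 M aq HCl, rt, 1 h; then conc. aq NH3 (6 equiv), MeOH, 0 °C; 2 (1.1 equiv) added over 2 h; rt, 16 h
Reagents that add atoms: ammonia, N
Why: Acid-catalysed hydration of the enol ether gives the lactol 3, whose open-chain form 5-hydroxypentanal then enters a Debus–Radziszewski imidazole synthesis with ammonia and the 1,2-dicarbonyl compound 2 (diimine formation, closure at the aldehyde carbon, loss of three molecules of water), a combination established for 2-alkyl-4-methylimidazoles; slow addition of 2 into excess ammonia and aldehyde limits its self-condensation, and no stereocentre is formed.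

Step 2
Reactants: 4 4-(4-methyl-1H-imidazol-2-yl)butan-1-ol
Product: 5 4-(4-iodo-5-methyl-1H-imidazol-2-yl)butan-1-ol
Conditions: NIS (1.05 equiv), MeCN, 0 °C to rt, dark, 2 h; aq Na2S2O3 wash
Reagents that add atoms: N-iodosuccinimide, O=C1CCC(=O)N1I
Why: Electrophilic aromatic substitution by the iodonium donor can only take place at C5, the single C–H of the electron-rich 2,4-dialkylimidazole (C4 and C5 being one position by prototropy), the primary alcohol is inert to NIS, and no stereocentre is formed.

Step 3
Reactants: 5 4-(4-iodo-5-methyl-1H-imidazol-2-yl)butan-1-ol; 6 3,4-dimethoxystyrene (4-ethenyl-1,2-dimethoxybenzene)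
Product: 8 cypholophine (4-{4-[2-(3,4-dimethoxyphenyl)ethyl]-5-methyl-1H-imidazol-2-yl}butan-1-ol), via 9-[2-(3,4-dimethoxyphenyl)ethyl]-9-borabicyclo[3.3.1]nonane 7 (not isolated)
Conditions: 6 (1.6 equiv), 9-BBN (0.5 M in THF, 1.5 equiv), 0 °C to rt, 4 h; then 5 (1 equiv), Pd(OAc)2 (5 mol%), SPhos (10 mol%), 3 M aq K3PO4 (3 equiv), THF, 65 °C, 12 h, argon
Reagents that add atoms: none
Why: 9-BBN adds its B–H across the vinyl group of 6 in a four-centre syn addition with boron on the terminal carbon, so the two-carbon link is already present in 7; hydroxide from the aqueous phosphate then turns 7 into a borate, zerovalent palladium inserts into the C4–I bond of 5, the primary alkyl group passes to palladium and reductive elimination forges the C4(sp2)–CH2(sp3) bond. The closest known reactions are the B-alkyl Suzuki–Miyaura coupling of heteroaryl halides and the Suzuki–Miyaura coupling of unprotected haloimidazoles. No ring is closed and no stereocentre is formed. The step needs coupling to outrun β-hydride elimination of the alkylpalladium and binding of the azole to the metal: the bulky electron-rich biarylphosphine speeds reductive elimination, and the 2-alkyl and 5-methyl groups flank both ring nitrogens. The free N–H and O–H are tolerated because no B–H is left (6 in slight excess), the alcohol is kept unacetylated so that aqueous base can be used, and no electrophilic carbon is generated near the veratrole ring.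

Step 4
Reactants: 8 cypholophine
Product: 9 O-acetylcypholophine (4-{4-[2-(3,4-dimethoxyphenyl)ethyl]-5-methyl-1H-imidazol-2-yl}butyl acetate)
Conditions: Ac2O (1.5 equiv), pyridine, DMAP (5 mol%), CH2Cl2, 0 °C to rt, 3 h; then MeOH, aq NaHCO3, rt, 1 h
Reagents that add atoms: acetic anhydride, CC(=O)OC(C)=O
Why: DMAP-catalysed nucleophilic acyl substitution acetylates the primary alcohol, while any N-acetylimidazole formed at the ring nitrogen is an activated amide that is cleaved again by the methanolic bicarbonate work-up under which the alkyl acetate is stable; no stereocentre is involved.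

**Compound list**
1 | 3,4-dihydro-2H-pyran | C1=COCCC1 | starting material
2 | methylglyoxal (2-oxopropanal) | CC(=O)C=O | starting material
3 | tetrahydro-2H-pyran-2-ol (lactol of 5-hydroxypentanal) | OC1CCCCO1 | intermediate
4 | 4-(4-methyl-1H-imidazol-2-yl)butan-1-ol | Cc1c[nH]c(CCCCO)n1 | intermediate
5 | 4-(4-iodo-5-methyl-1H-imidazol-2-yl)butan-1-ol | Cc1[nH]c(CCCCO)nc1I | intermediate
6 | 3,4-dimethoxystyrene (4-ethenyl-1,2-dimethoxybenzene) | COc1ccc(C=C)cc1OC | starting material
7 | 9-[2-(3,4-dimethoxyphenyl)ethyl]-9-borabicyclo[3.3.1]nonane | COc1ccc(CCB2C3CCCC2CCC3)cc1OC | intermediate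
8 | cypholophine, 4-{4-[2-(3,4-dimethoxyphenyl)ethyl]-5-methyl-1H-imidazol-2-yl}butan-1-ol | COc1ccc(CCc2nc(CCCCO)[nH]c2C)cc1OC | intermediate
9 | O-acetylcypholophine, 4-{4-[2-(3,4-dimethoxyphenyl)ethyl]-5-methyl-1H-imidazol-2-yl}butyl acetate | COc1ccc(CCc2nc(CCCCOC(C)=O)[nH]c2C)cc1OC | target

Total step count: 4. Longest linear sequence: 4 steps (1 → 4 → 5 → 8 → 9).

Steps most likely to fail, in this order: step 3, step 1, step 2.

For step 3, the unprotected azole may bind palladium and stall the catalytic cycle, or the alkylpalladium may undergo β-hydride elimination, so that the iodide is only reduced. The fallback sets out from 5 and returns at 8. A Sonogashira coupling of 5 with commercial 4-ethynyl-1,2-dimethoxybenzene (PdCl2(PPh3)2, CuI, K2CO3, DMF, 60 °C) should give the alkyne 4-{4-[(3,4-dimethoxyphenyl)ethynyl]-5-methyl-1H-imidazol-2-yl}butan-1-ol F1. This path has no alkylpalladium that could eliminate. Hydrogenation of F1 (H2, Pd/C, EtOH, rt) should then saturate the link and give 8.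

For step 1, methylglyoxal may be consumed by self-condensation with ammonia faster than the lactol delivers its aldehyde, leaving tar and little of the wanted imidazole. The fallback sets out from 3 (made from 1 as before) and returns at 4. Condensation of 3 with propane-1,2-diamine (CH2Cl2, 0 °C) and oxidation of the resulting aminal in the same flask with NBS should give the imidazoline 4-(4-methyl-4,5-dihydro-1H-imidazol-2-yl)butan-1-ol F2. The partly saturated ring is then dehydrogenated with PhI(OAc)2 and K2CO3 in DMSO at rt to 4.

For step 2, the electron-rich ring may be oxidised, or the iodide may lose iodine again on work-up and storage (light, acid), so that 4 is recovered. The fallback sets out from 4 and returns at 8 without any halide. Hydroxymethylation at C5 with aqueous formaldehyde and NaOH should give 4-[4-(hydroxymethyl)-5-methyl-1H-imidazol-2-yl]butan-1-ol F3. MnO2 (dioxane, 60 °C) should oxidise only the ring-bound carbinol to 2-(4-hydroxybutyl)-5-methyl-1H-imidazole-4-carbaldehyde F4. A Wittig reaction with the ylide from (3,4-dimethoxybenzyl)triphenylphosphonium bromide (NaOMe, MeOH) should give 4-{4-[2-(3,4-dimethoxyphenyl)ethenyl]-5-methyl-1H-imidazol-2-yl}butan-1-ol F5 as an E/Z mixture. Hydrogenation (H2, Pd/C, EtOH) should then deliver 8.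

**Further compounds**
F1 | step 3 | 4-{4-[(3,4-dimethoxyphenyl)ethynyl]-5-methyl-1H-imidazol-2-yl}butan-1-ol | COc1ccc(C#Cc2nc(CCCCO)[nH]c2C)cc1OC
F2 | step 1 | 4-(4-methyl-4,5-dihydro-1H-imidazol-2-yl)butan-1-ol (racemic) | CC1CN=C(CCCCO)N1
F3 | step 2 | 4-[4-(hydroxymethyl)-5-methyl-1H-imidazol-2-yl]butan-1-ol | Cc1[nH]c(CCCCO)nc1CO
F4 | step 2 | 2-(4-hydroxybutyl)-5-methyl-1H-imidazole-4-carbaldehyde | Cc1[nH]c(CCCCO)nc1C=O
F5 | step 2 | 4-{4-[2-(3,4-dimethoxyphenyl)ethenyl]-5-methyl-1H-imidazol-2-yl}butan-1-ol (E/Z mixture) | COc1ccc(C=Cc2nc(CCCCO)[nH]c2C)cc1OC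
A1 | direct plan | 5-acetoxypentanamide (5-amino-5-oxopentyl acetate) | CC(=O)OCCCCC(N)=O
A2 | direct plan | 3-(3,4-dimethoxyphenyl)propanal | COc1ccc(CCC=O)cc1OC
A3 | direct plan | 5-({3-(3,4-dimethoxyphenyl)-1-[(4-methylphenyl)sulfonyl]propyl}amino)-5-oxopentyl acetate (racemic) | COc1ccc(CCC(NC(=O)CCCCOC(C)=O)S(=O)(=O)c2ccc(C)cc2)cc1OC
A4 | direct plan | 5-{[(E)-3-(3,4-dimethoxyphenyl)propylidene]amino}-5-oxopentyl acetate | COc1ccc(CC/C=N/C(=O)CCCCOC(C)=O)cc1OC
A5 | direct plan | acetaldehyde | CC=O
A6 | direct plan | 5-{[1-(3,4-dimethoxyphenyl)-4-oxopentan-3-yl]amino}-5-oxopentyl acetate (racemic) | COc1ccc(CCC(NC(=O)CCCCOC(C)=O)C(C)=O)cc1OC
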